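**Retrosynthetic overview**

- Ring B is closed last, through the C1–C8 bond, by an acid-triggered biomimetic cation cyclisation of a monocyclic dienone that carries two identical lavandulyl groups on one carbon. Ring A is the original phloroglucinol ring.
- The key disconnection is the C2–OMe bond. It is made one step earlier, on the monocyclic triketone, where that carbon is the only oxygenated ring carbon not next to the quaternary centre (new boronic-acid-catalysed methanolysis).
- The C-prenyl and both C-lavandulyl bonds come from enolate/phenoxide alkylations. A formyl group blocks the third ring carbon so both lavandulyl groups go to one carbon, then leaves as methyl formate.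
- (S)-Lavandulyl triflate comes from an Evans deconjugative prenylation. Its single stereocentre is the source of all four stereocentres of the target.

Assumption: anions formed by the bases named in the Conditions are treated as activated forms of the numbered compounds and are not numbered separately.

**Route**

Step 1
Reactants: 1 (4S)-4-benzyl-1,3-oxazolidin-2-one; 2 3-methylbut-2-enoyl chloride
Product: 3 (4S)-4-benzyl-3-(3-methylbut-2-enoyl)-1,3-oxazolidin-2-one
Conditions: n-BuLi, THF, −78 °C; then 2, −78 → 0 °C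
Reagents that add atoms: none
Why: N-acylation of the lithiated Evans oxazolidinone with an acid chloride (auxiliary attachment); no stereocentre is formed and the auxiliary centre is untouched.

Step 2
Reactants: 3 (4S)-4-benzyl-3-(3-methylbut-2-enoyl)-1,3-oxazolidin-2-one; 4 1-bromo-3-methylbut-2-ene
Product: 5 (4S)-4-benzyl-3-[(2S)-5-methyl-2-(prop-1-en-2-yl)hex-4-enoyl]-1,3-oxazolidin-2-one
Conditions: NaN(SiMe3)2 (1.05 equiv), THF, −78 °C; then 4, −78 → −20 °C
Reagents that add atoms: none
Why: Evans deconjugative α-alkylation: γ-deprotonation gives the chelated (Z)-dienolate, which reacts at the α-carbon with prenyl bromide on the face away from the benzyl group, setting the (2S) centre that later supplies both C7 and the side-chain centre of the target.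

Step 3
Reactants: 5 (4S)-4-benzyl-3-[(2S)-5-methyl-2-(prop-1-en-2-yl)hex-4-enoyl]-1,3-oxazolidin-2-one
Product: 6 (2S)-5-methyl-2-(prop-1-en-2-yl)hex-4-en-1-ol
Conditions: LiBH4, H2O (1 equiv), Et2O, 0 °C
Reagents that add atoms: none
Why: Reductive removal of the Evans auxiliary with LiBH4 (hydride attack at the exocyclic imide carbonyl) gives the primary alcohol without touching the β,γ-alkene or the α-centre.

Step 4
Reactants: 6 (2S)-5-methyl-2-(prop-1-en-2-yl)hex-4-en-1-ol
Product: 7 (2S)-5-methyl-2-(prop-1-en-2-yl)hex-4-en-1-yl trifluoromethanesulfonate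
Conditions: Tf2O, 2,6-lutidine, CH2Cl2, −78 °C; cold pentane/silica filtration, used at once
Reagents that add atoms: trifluoromethanesulfonic anhydride, O=S(=O)(C(F)(F)F)OS(=O)(=O)C(F)(F)F
Why: O-sulfonylation of a primary alcohol (triflate formation) at low temperature with a hindered pyridine base; the stereocentre is one carbon away from the reacting oxygen and is not affected.

Step 5
Reactants: 8 phenyl(2,4,6-trihydroxyphenyl)methanone
Product: 10 3-benzoyl-2,4,6-trihydroxybenzaldehyde, via Vilsmeier adduct 9 (not isolated)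
Conditions: POCl3 (1.1 equiv), DMF, EtOAc, 0 °C → rt; then H2O, 50 °C
Reagents that add atoms: N,N-dimethylformamide, CN(C)C=O; water, O
Why: Vilsmeier–Haack formylation of the electron-rich phloroglucinol ring at one of its two equivalent free positions; the formyl group deactivates the ring against a second formylation and then serves as a removable blocking group.

Step 6
Reactants: 10 3-benzoyl-2,4,6-trihydroxybenzaldehyde; 7 (2S)-5-methyl-2-(prop-1-en-2-yl)hex-4-en-1-yl trifluoromethanesulfonate (first equivalent)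
Product: 12 3-benzoyl-2,4-dihydroxy-6-oxo-5,5-bis[(2R)-5-methyl-2-(prop-1-en-2-yl)hex-4-en-1-yl]cyclohexa-1,3-diene-1-carbaldehyde, via mono-lavandulyl arene 11 (not isolated)
Conditions: LiN(SiMe3)2 (3.1 equiv), THF, −78 °C; 7 (1.1 equiv), → 0 °C; then LiN(SiMe3)2 (1.1 equiv), 7 (1.2 equiv), −78 → 0 °C; aq HCl work-up
Reagents that add atoms: (2S)-5-methyl-2-(prop-1-en-2-yl)hex-4-en-1-yl trifluoromethanesulfonate (second equivalent of 7), C=C(C)[C@H](CC=C(C)C)COS(=O)(=O)C(F)(F)F
Why: Twofold phenoxide C-alkylation ending in alkylative dearomatisation, each SN2 reaction consuming one equivalent of 7: the two acylated ring carbons are not nucleophilic, so both alkylations of the lithium phenoxide (tight Li–O ion pairs favour C- over O-attack) occur at the only free carbon, which becomes a quaternary carbon with two identical groups and is therefore not a stereocentre (the side-chain descriptor changes from S to R only through CIP priorities).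

Step 7
Reactants: 12 3-benzoyl-2,4-dihydroxy-6-oxo-5,5-bis[(2R)-5-methyl-2-(prop-1-en-2-yl)hex-4-en-1-yl]cyclohexa-1,3-diene-1-carbaldehyde; 4 1-bromo-3-methylbut-2-ene
Product: 14 4-benzoyl-3,5-dihydroxy-2-(3-methylbut-2-en-1-yl)-6,6-bis[(2R)-5-methyl-2-(prop-1-en-2-yl)hex-4-en-1-yl]cyclohexa-2,4-dien-1-one, via deformylated triketone 13 (not isolated)
Conditions: K2CO3 (3 equiv), MeOH, 45 °C, Ar sweep; then 0 °C, 4 (1.05 equiv)
Reagents that add atoms: none
Why: Retro-Claisen deformylation (the formyl group is the most electrophilic acyl of the triacylmethane unit and leaves as volatile methyl formate) followed by lupulone-type C-prenylation of the vinylogous acid anion at its single CH carbon in protic medium, where hydrogen bonding suppresses O-alkylation.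

Step 8
Reactants: 14 4-benzoyl-3,5-dihydroxy-2-(3-methylbut-2-en-1-yl)-6,6-bis[(2R)-5-methyl-2-(prop-1-en-2-yl)hex-4-en-1-yl]cyclohexa-2,4-dien-1-one
Product: 15 4-benzoyl-5-hydroxy-3-methoxy-2-(3-methylbut-2-en-1-yl)-6,6-bis[(2R)-5-methyl-2-(prop-1-en-2-yl)hex-4-en-1-yl]cyclohexa-2,4-dien-1-one
Conditions: 3,4,5-F3C6H2B(OH)2 (20 mol%), MeOH–PhMe 1:1, 3 Å MS, 50 °C, Ar
Reagents that add atoms: methanol, CO
Why: Proposed new method: an electron-poor arylboronic acid serves as a neutral catalyst for dehydrative methanolysis of the enolised triketone (a vinylogous Fischer esterification): it condenses reversibly with the benzoyl-oxygen/ring-enol-oxygen pairs to give six-membered boron chelates in which the chelated ring carbon is an activated vinylogous acyl carbon, methanol can add only at C3 because C1 and C5 are neopentyl-type carbons shielded on both faces by the two lavandulyl CH2 groups on C6, collapse of the adduct expels the boron-bound oxygen while the sieves take up water, any attack at the exocyclic benzoyl carbon is reversible and drains to the endocyclic ether that keeps the C5–OH···O=C(Ph) hydrogen bond, and the non-acidic medium leaves both isopropenyl groups untouched; the closest known reaction types are boric/boronic acid-catalysed esterification of α-hydroxy carboxylic acids through chelated acyloxyboron species and Brønsted acid-catalysed formation of vinylogous esters from 1,3-diones and methanol.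

Step 9
Reactants: 15 4-benzoyl-5-hydroxy-3-methoxy-2-(3-methylbut-2-en-1-yl)-6,6-bis[(2R)-5-methyl-2-(prop-1-en-2-yl)hex-4-en-1-yl]cyclohexa-2,4-dien-1-one
Product: 16 (1R,5R,7R)-3-benzoyl-2-methoxy-8,8-dimethyl-1,7-bis(3-methylbut-2-en-1-yl)-5-[(2R)-5-methyl-2-(prop-1-en-2-yl)hex-4-en-1-yl]bicyclo[3.3.1]non-2-ene-4,9-dione
Conditions: HCO2H–CH2Cl2 1:1, 0 °C → rt, ca. 2 h; NaHCO3 quench at full conversion
Reagents that add atoms: none
Why: Biomimetic cation–olefin cyclisation of the kind used for clusianone-class cores (Markovnikov protonation of an isopropenyl group and six-ring C-alkylation of the dienol ether at C2, the prenyl-bearing carbon, which is more electron-rich than the benzoyl-bearing C4): the two lavandulyl groups are diastereotopic and only the one whose chair-like transition state keeps the prenyl group on the future C7 equatorial (exo) closes readily, so the (R) centre carried in from 7 becomes C7 and dictates the R configuration of both new bridgeheads C1 and C5, while the second lavandulyl group keeps its (R) centre on C5 and its isopropenyl group is no more acid-labile than the three prenyl groups.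

**Compound list**

1 | (4S)-4-benzyl-1,3-oxazolidin-2-one | O=C1OC[C@H](Cc2ccccc2)N1 | starting material
2 | 3-methylbut-2-enoyl chloride | CC(C)=CC(=O)Cl | starting material
3 | (4S)-4-benzyl-3-(3-methylbut-2-enoyl)-1,3-oxazolidin-2-one | CC(C)=CC(=O)N1[C@@H](Cc2ccccc2)COC1=O | intermediate
4 | 1-bromo-3-methylbut-2-ene (prenyl bromide) | CC(C)=CCBr | starting material
5 | (4S)-4-benzyl-3-[(2S)-5-methyl-2-(prop-1-en-2-yl)hex-4-enoyl]-1,3-oxazolidin-2-one | C=C(C)[C@H](CC=C(C)C)C(=O)N1[C@@H](Cc2ccccc2)COC1=O | intermediate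
6 | (2S)-5-methyl-2-(prop-1-en-2-yl)hex-4-en-1-ol ((S)-lavandulol) | C=C(C)[C@H](CC=C(C)C)CO | intermediate
7 | (2S)-5-methyl-2-(prop-1-en-2-yl)hex-4-en-1-yl trifluoromethanesulfonate | C=C(C)[C@H](CC=C(C)C)COS(=O)(=O)C(F)(F)F | intermediate
8 | phenyl(2,4,6-trihydroxyphenyl)methanone | O=C(c1ccccc1)c1c(O)cc(O)cc1O | starting material
9 | 4-benzoyl-6-[(dimethylamino)methylidene]-3,5-dihydroxycyclohexa-2,4-dien-1-one (Vilsmeier adduct, neutral form of the iminium salt) | CN(C)C=C1C(=O)C=C(O)C(C(=O)c2ccccc2)=C1O | intermediate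
10 | 3-benzoyl-2,4,6-trihydroxybenzaldehyde | O=Cc1c(O)cc(O)c(C(=O)c2ccccc2)c1O | intermediate
11 | 3-benzoyl-2,4,6-trihydroxy-5-[(2R)-5-methyl-2-(prop-1-en-2-yl)hex-4-en-1-yl]benzaldehyde | C=C(C)[C@H](CC=C(C)C)Cc1c(O)c(C=O)c(O)c(C(=O)c2ccccc2)c1O | intermediate
12 | 3-benzoyl-2,4-dihydroxy-6-oxo-5,5-bis[(2R)-5-methyl-2-(prop-1-en-2-yl)hex-4-en-1-yl]cyclohexa-1,3-diene-1-carbaldehyde | O=CC1=C(O)C(C(=O)c2ccccc2)=C(O)C(C[C@@H](CC=C(C)C)C(C)=C)(C[C@@H](CC=C(C)C)C(C)=C)C1=O | intermediate
13 | 4-benzoyl-3,5-dihydroxy-6,6-bis[(2R)-5-methyl-2-(prop-1-en-2-yl)hex-4-en-1-yl]cyclohexa-2,4-dien-1-one | O=C1C=C(O)C(C(=O)c2ccccc2)=C(O)C1(C[C@@H](CC=C(C)C)C(C)=C)C[C@@H](CC=C(C)C)C(C)=C | intermediate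
14 | 4-benzoyl-3,5-dihydroxy-2-(3-methylbut-2-en-1-yl)-6,6-bis[(2R)-5-methyl-2-(prop-1-en-2-yl)hex-4-en-1-yl]cyclohexa-2,4-dien-1-one | CC(C)=CCC1=C(O)C(C(=O)c2ccccc2)=C(O)C(C[C@@H](CC=C(C)C)C(C)=C)(C[C@@H](CC=C(C)C)C(C)=C)C1=O | intermediate
15 | 4-benzoyl-5-hydroxy-3-methoxy-2-(3-methylbut-2-en-1-yl)-6,6-bis[(2R)-5-methyl-2-(prop-1-en-2-yl)hex-4-en-1-yl]cyclohexa-2,4-dien-1-one | CC(C)=CCC1=C(OC)C(C(=O)c2ccccc2)=C(O)C(C[C@@H](CC=C(C)C)C(C)=C)(C[C@@H](CC=C(C)C)C(C)=C)C1=O | intermediate
16 | (1R,5R,7R)-3-benzoyl-2-methoxy-8,8-dimethyl-1,7-bis(3-methylbut-2-en-1-yl)-5-[(2R)-5-methyl-2-(prop-1-en-2-yl)hex-4-en-1-yl]bicyclo[3.3.1]non-2-ene-4,9-dione | C=C(C)[C@H](CC=C(C)C)C[C@@]12C[C@@H](CC=C(C)C)C(C)(C)[C@@](CC=C(C)C)(C1=O)C(OC)=C(C(=O)c1ccccc1)C2=O | target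

**Step count and risks**

Total: 9 steps. Longest linear sequence: 8 steps (steps 1–4, then 6–9); step 5 is a one-step branch from 8.

Steps most likely to fail:

Step 6 (double C-lavandulylation). The doubly acylated ring is a weaker carbon nucleophile, the triflate is a hard electrophile (risk of O-alkylation), and the second alkylation is at an already substituted carbon. The fallback sets out from 8 and returns to the route at 12. The more nucleophilic monoacyl arene 8 is C-alkylated first (LiN(SiMe3)2, THF, 0.8 equiv of 7) to give phenyl{2,4,6-trihydroxy-3-[(2R)-5-methyl-2-(prop-1-en-2-yl)hex-4-en-1-yl]phenyl}methanone F1. Vilsmeier–Haack formylation of its last free ring carbon (POCl3, DMF, EtOAc, 0 °C; then aqueous NaOAc) gives, through the adduct 4-benzoyl-6-[(dimethylamino)methylidene]-3,5-dihydroxy-2-[(2R)-5-methyl-2-(prop-1-en-2-yl)hex-4-en-1-yl]cyclohexa-2,4-dien-1-one F2, the aldehyde 11, which is now isolated. One further alkylation with 7 (LiN(SiMe3)2, THF) is then the established alkylative dearomatisation of a fully substituted acylphloroglucinol and gives 12.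

Step 8 (the proposed boronic-acid-catalysed methanolysis). Turnover may be blocked by the chelating product, or the exocyclic benzoyl carbon may compete. The fallback uses known chemistry, sets out from 14 and returns at 15. TsCl, Et3N, CH2Cl2, −20 °C sulfonylates the least hindered enol oxygen to give 6-benzoyl-5-hydroxy-2-(3-methylbut-2-en-1-yl)-3-oxo-4,4-bis[(2R)-5-methyl-2-(prop-1-en-2-yl)hex-4-en-1-yl]cyclohexa-1,5-dien-1-yl 4-methylbenzenesulfonate F3. NaOMe in MeOH at 0 °C then replaces the tosylate by addition–elimination at the same carbon to give 15. Both are standard reactions of enolised 1,3-diones.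

Step 9 (group-selective cationic cyclisation). Possible failures are poor discrimination between the two lavandulyl groups, closure at the benzoyl-bearing carbon, O-cyclisation, or loss of the methyl enol ether in acid. The fallback sets out from 14 and returns at 16. It changes the order of ring closure and etherification. The free triketone 14, the substrate class for which the formic acid cyclisation is established, is cyclised (HCO2H, rt) to (1R,5R,7R)-3-benzoyl-2-hydroxy-8,8-dimethyl-1,7-bis(3-methylbut-2-en-1-yl)-5-[(2R)-5-methyl-2-(prop-1-en-2-yl)hex-4-en-1-yl]bicyclo[3.3.1]non-2-ene-4,9-dione F4. F4 is then O-methylated with Me3SiCHN2 (MeOH–PhMe, 0 °C). This methylation is not site-selective, and 16 is isolated by chromatography.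

**Further compounds**

F1 | step 6 | phenyl{2,4,6-trihydroxy-3-[(2R)-5-methyl-2-(prop-1-en-2-yl)hex-4-en-1-yl]phenyl}methanone | C=C(C)[C@H](CC=C(C)C)Cc1c(O)cc(O)c(C(=O)c2ccccc2)c1O
F2 | step 6 | 4-benzoyl-6-[(dimethylamino)methylidene]-3,5-dihydroxy-2-[(2R)-5-methyl-2-(prop-1-en-2-yl)hex-4-en-1-yl]cyclohexa-2,4-dien-1-one | CN(C)C=C1C(=O)C(C[C@@H](CC=C(C)C)C(C)=C)=C(O)C(C(=O)c2ccccc2)=C1O
F3 | step 8 | 6-benzoyl-5-hydroxy-2-(3-methylbut-2-en-1-yl)-3-oxo-4,4-bis[(2R)-5-methyl-2-(prop-1-en-2-yl)hex-4-en-1-yl]cyclohexa-1,5-dien-1-yl 4-methylbenzenesulfonate | CC(C)=CCC1=C(OS(=O)(=O)c2ccc(C)cc2)C(C(=O)c2ccccc2)=C(O)C(C[C@@H](CC=C(C)C)C(C)=C)(C[C@@H](CC=C(C)C)C(C)=C)C1=O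
F4 | step 9 | (1R,5R,7R)-3-benzoyl-2-hydroxy-8,8-dimethyl-1,7-bis(3-methylbut-2-en-1-yl)-5-[(2R)-5-methyl-2-(prop-1-en-2-yl)hex-4-en-1-yl]bicyclo[3.3.1]non-2-ene-4,9-dione | C=C(C)[C@H](CC=C(C)C)C[C@@]12C[C@@H](CC=C(C)C)C(C)(C)[C@@](CC=C(C)C)(C1=O)C(O)=C(C(=O)c1ccccc1)C2=O
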